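The eta run looks slow: after 4.00 h it holds target at 13.2% of the charge. One run stands so far, and three flasks are to be judged from it.

| setting | eta | Tuesday's | Sunday's | Friday's |
|---|---|---|---|---|
| substrate | 10 mM | 10 mM | 10 mM | 10 mM |
| reagent | 1.05 equiv | 1.05 equiv | 1.05 equiv | 1.05 equiv |
| free catalyst | 0.17 mol% | 0.11 mol% | 0.11 mol% | 0.11 mol% |
| temperature | 60 °C | 60 °C | 75 °C | 90 °C |
| remark | run made earlier |  |  |  |
| time |  | 20 h | 20 h | 20 h |

eta run (percent of the substrate charged)

| time / h | target / % |
|---|---|
| 0.333 | 1.7 |
| 0.667 | 2.8 |
| 1.50 | 6.6 |
| 4.00 | 13.2 |

(each reading ± 0.3 percentage points)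

- percent here means substrate units held: one spent catalyst counts as two
- reactions considered so far: substrate + free catalyst <-> catalyst intermediate A; reagent + catalyst intermediate A <-> catalyst intermediate B; catalyst intermediate B <-> free catalyst + target; free catalyst + target -> free catalyst + over-reaction product; 2 catalyst intermediate A -> spent catalyst
- the earlier runs do not show what temperature does; that part of a forecast is a guess
- no earlier run changes the charge of free catalyst; that part of a forecast is a guess

- the best flask by amount of target, in percent of the substrate charged; "all alike" if 1.5 percentage points covers them all (Tuesday's / Sunday's / Friday's / all alike)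
- amount of target at the end, in percent of the substrate charged, Tuesday's
- amount of target at the end, in percent of the substrate charged, Sunday's
- amount of target at the end, in percent of the substrate charged, Friday's

Two numbers in the eta run don't go together. Up to 1.50 h target gains 0.0440 /h of the charge, and from there to 4.00 h it gains 0.0264 /h, yet at 4.00 h target is 13.2% of the charge. I read this as target being lost as it forms: free catalyst + target goes on to over-reaction product, pseudo-first-order at steady free catalyst. The gain is then the making minus a loss constant times the mean target, 3.30% and 9.90% on the two stretches. Taking the first gain as the making gives a loss constant of 0.178 /h. Putting that back raises the making to 0.0499 /h and the loss constant to 0.237 /h. Going round until both stretches agree gives 0.267 /h and a making of 0.0528 /h.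

The target ceiling, 19.8%, is the making over the loss constant, the level where target stops gaining. I guess that both go with the catalyst, so the ceiling holds at 0.11 mol% while the loss constant falls to 0.173 /h. Its time, 5.78 h, is shorter than 20 h, so I expect about 19.2% for Tuesday's. The runs don't show what heat does, so I carry the same ceiling to Sunday's and Friday's as a guess, which reads as all alike.

The forecast names Sunday's, with 25%, 29% and 26% for Tuesday's, Sunday's and Friday's. It reads the slowing differently: “That fits second-order catalyst death”. Its Tuesday's figure is higher than mine.

The flasks give 21.3%, 11.6% and 4.08% in that order, so the best is Tuesday's.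

    substrate + free catalyst ⇌ catalyst intermediate A (K = 70.0 /M, k = 5.70 /M/s, Ea = 51.0 kJ/mol, ΔH = −47.0 kJ/mol)
    reagent + catalyst intermediate A ⇌ catalyst intermediate B (K = 95.0 /M, k = 12.0 /M/s, Ea = 36.0 kJ/mol, ΔH = −48.0 kJ/mol)
    catalyst intermediate B ⇌ free catalyst + target (K = 0.0120 M, k = 2.30 /s, Ea = 98.0 kJ/mol, ΔH = −53.0 kJ/mol)
    free catalyst + target → free catalyst + over-reaction product (k = 15.0 /M/s, Ea = 57.0 kJ/mol)
    2 catalyst intermediate A → spent catalyst (k = 4.50 /M/s, Ea = 60.0 kJ/mol)
    (constants at 90 °C)

Tuesday's ends at 21.3% against the ceiling of 19.8%, and from 10.0 h to 20.0 h it loses substrate at 0.0188 /h of the charge, more than the 0.0157 /h it gains as over-reaction product. Sunday's over the same hours loses substrate at 0.0203 /h and gains over-reaction product at 0.0257 /h, which on its mean target is a loss constant of 0.180 /h and a ceiling of 11.3%, lower than 19.8%, and its target falls from 17.0% to 11.6%.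

(The data come from a simulation from invented constants; the scatter is artificial.)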